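## Retrosynthetic overview

- The conjugated acid (C17) comes from Pd-hydroxycarbonylation of a Δ7 enol triflate, made by kinetic enolisation of an 8-oxo-labdane (labdane numbering used for positions).
- C13 and the saturated ring A come from one asymmetric hydrogenation of a dienyl keto acetate.
- Ring B is made by a one-carbon ring expansion of a trans-hydrindenone: CH2Br2 supplies C9, the quaternary C10 migrates from C8 to C9, and the resulting C9 enolate is allylated with the C11–C15 bromo acetate.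
- The trans-hydrindenone comes from ring-closing metathesis of a trans-2-allyl-2-methyl-3-(1,1-dimethylallyl)cyclopentanone, made by enantioselective conjugate reverse prenylation and enolate allylation of 2-methylcyclopent-2-enone.
- Ring order: cyclopentanone (bought) → ring A (metathesis) → ring B (five- to six-membered expansion).

Assumption: 1 (as THF solution), 3, 4, 9, 10, 12 and 19 are taken as commercially available, and the catalyst enantiomers in steps 2 and 6 are named by the face they must deliver and would be fixed by a short screen.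

## Route

Step 1
Reactants: 1 (3-methylbut-2-en-1-yl)magnesium chloride
Product: 2 (3-methylbut-2-en-1-yl)trimethylsilane
Conditions: TMSCl, THF, 0 °C → rt
Reagents that add atoms: chlorotrimethylsilane, C[Si](C)(C)Cl
Why: Electrophilic silylation of the allylic Grignard reagent at its less hindered α-terminus gives the primary prenylsilane needed for γ-selective transfer; no stereocentre is formed.

Step 2
Reactants: 2 (3-methylbut-2-en-1-yl)trimethylsilane; 3 2-methylcyclopent-2-en-1-one; 4 allyl bromide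
Product: 7 (2S,3S)-2-allyl-2-methyl-3-(2-methylbut-3-en-2-yl)cyclopentan-1-one, via silyl enol ether 5 (not isolated), via lithium enolate 6 (not isolated)
Conditions: chiral IDPi acid (3 mol%), PhMe, −60 °C; then MeLi, THF, 0 °C; then 4, DMPU, −78 → 0 °C
Reagents that add atoms: none
Why: Proposed new method: an enantioselective conjugate Hosomi–Sakurai reverse prenylation under silylium–IDPi ion-pair catalysis, in which the IDPi acid is silylated by 2, Me3Si+ activates enone 3 as a siloxyallyl cation held in the chiral anion pocket, 2 attacks the β-carbon through its γ-carbon (SE2′) on the Re face (sets C3 as S, the future C5), and the β-silyl cation hands Me3Si+ back to the anion to leave the regiodefined enol ether 5; MeLi then unmasks enolate 6, which is allylated anti to the bulky C3 group (sets quaternary C2 as S, the future C10, trans); the closest known chemistry is IDPi-catalysed asymmetric Mukaiyama–Michael addition and aldehyde Hosomi–Sakurai allylation, and the racemic Lewis-acid conjugate Sakurai reaction of prenylsilane.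

Step 3
Reactants: 7 (2S,3S)-2-allyl-2-methyl-3-(2-methylbut-3-en-2-yl)cyclopentan-1-one
Product: 8 (3aS,7aS)-4,4,7a-trimethyl-2,3,3a,4,7,7a-hexahydro-1H-inden-1-one
Conditions: Hoveyda–Grubbs II (3 mol%), CH2Cl2, 40 °C
Reagents that add atoms: none
Why: Ring-closing olefin metathesis of the trans-disposed allyl and 1,1-dimethylallyl groups closes ring A as a trans-fused cyclohexene with loss of ethene; no stereocentre is touched.

Step 4
Reactants: 9 4-methyl-3,6-dihydro-2H-pyran; 10 acetyl bromide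
Product: 11 (3Z)-5-bromo-3-methylpent-3-en-1-yl acetate
Conditions: ZnBr2 (5 mol%), CH2Cl2, −20 → 0 °C
Reagents that add atoms: none
Why: Lewis-acid-promoted acyl halide cleavage of the cyclic allylic ether (O-acylation, then bromide attack at the allylic C6) gives the bromo acetate, and the ring fixes the trisubstituted alkene as Z.

Step 5
Reactants: 8 (3aS,7aS)-4,4,7a-trimethyl-2,3,3a,4,7,7a-hexahydro-1H-inden-1-one; 12 dibromomethane; 11 (3Z)-5-bromo-3-methylpent-3-en-1-yl acetate
Product: 16 (3Z)-3-methyl-5-[(1R,4aS,8aS)-5,5,8a-trimethyl-2-oxo-1,2,3,4,4a,5,8,8a-octahydronaphthalen-1-yl]pent-3-en-1-yl acetate, via lithium dibromomethyl carbinolate 13 (not isolated), via ring-expanded lithium enolate 14 (not isolated), via 9-epi ketone 15 (not isolated)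
Conditions: 12, LiTMP, THF, −90 °C; 8; n-BuLi (1.0 equiv), −90 → −40 °C; then 11, DMPU, −40 → 0 °C; then DBU (0.2 equiv), PhMe, 60 °C
Reagents that add atoms: none
Why: β-Oxido carbenoid (Nozaki-type) one-carbon ring expansion, in which LiCHBr2 adds to the ketone and Br/Li exchange triggers the 1,2-shift of the more substituted C7a (future C10, with retention) onto the new carbon (C9), giving ring B as its regiodefined C9 enolate 14; this is C-allylated by 11 mainly anti to the angular methyl (15), and DBU equilibrates C9 to the equatorial 9β (1R) epimer 16.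

Step 6
Reactants: 16 (3Z)-3-methyl-5-[(1R,4aS,8aS)-5,5,8a-trimethyl-2-oxo-1,2,3,4,4a,5,8,8a-octahydronaphthalen-1-yl]pent-3-en-1-yl acetate
Product: 17 (3S)-3-methyl-5-[(1R,4aS,8aS)-5,5,8a-trimethyl-2-oxodecahydronaphthalen-1-yl]pentyl acetate
Conditions: [Ir(cod)(chiral pyridyl-phosphinite)]BArF (2 mol%), H2 (50 bar), CH2Cl2, rt
Reagents that add atoms: none
Why: Ir–P,N-catalysed asymmetric hydrogenation of the unfunctionalised Z-trisubstituted alkene delivers H2 to the C13 Si face under catalyst control (13S) and also saturates the ring A alkene, leaving ketone and acetate intact.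

Step 7
Reactants: 17 (3S)-3-methyl-5-[(1R,4aS,8aS)-5,5,8a-trimethyl-2-oxodecahydronaphthalen-1-yl]pentyl acetate
Product: 18 (3S)-3-methyl-5-[(1R,4aS,8aS)-5,5,8a-trimethyl-2-(trifluoromethanesulfonyloxy)-1,4,4a,5,6,7,8,8a-octahydronaphthalen-1-yl]pentyl acetate
Conditions: KHMDS (1.05 equiv), THF, −78 °C; PhNTf2, −78 → 0 °C
Reagents that add atoms: N-phenylbis(trifluoromethanesulfonimide), O=S(=O)(N(c1ccccc1)S(=O)(=O)C(F)(F)F)C(F)(F)F
Why: Kinetic deprotonation at the unhindered C7 methylene (not the tertiary C9–H, and faster than the acetate) followed by O-triflation gives the Δ7 enol triflate regioselectively; no stereocentre changes.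

Step 8
Reactants: 18 (3S)-3-methyl-5-[(1R,4aS,8aS)-5,5,8a-trimethyl-2-(trifluoromethanesulfonyloxy)-1,4,4a,5,6,7,8,8a-octahydronaphthalen-1-yl]pentyl acetate; 19 carbon monoxide
Product: 20 (1R,4aS,8aS)-1-[(3S)-5-acetoxy-3-methylpentyl]-5,5,8a-trimethyl-1,4,4a,5,6,7,8,8a-octahydronaphthalene-2-carboxylic acid
Conditions: Pd(OAc)2 (5 mol%), dppf, CO (1 atm), KOAc, DMF–H2O, 60 °C
Reagents that add atoms: water, O
Why: Pd-catalysed hydroxycarbonylation of the vinyl triflate (oxidative addition, CO insertion, hydrolysis of the acyl-palladium) installs C17 as the conjugated acid without touching the stereocentres or the acetate.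

## Compound list

1 | (3-methylbut-2-en-1-yl)magnesium chloride | CC(C)=CC[Mg]Cl | starting material
2 | (3-methylbut-2-en-1-yl)trimethylsilane | CC(C)=CC[Si](C)(C)C | intermediate
3 | 2-methylcyclopent-2-en-1-one | CC1=CCCC1=O | starting material
4 | allyl bromide | C=CCBr | starting material
5 | trimethyl{[(3S)-2-methyl-3-(2-methylbut-3-en-2-yl)cyclopent-1-en-1-yl]oxy}silane | C[Si](C)(C)OC1=C(C)[C@H](C(C)(C)C=C)CC1 | intermediate
6 | lithium (3S)-2-methyl-3-(2-methylbut-3-en-2-yl)cyclopent-1-en-1-olate | [Li]OC1=C(C)[C@H](C(C)(C)C=C)CC1 | intermediate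
7 | (2S,3S)-2-allyl-2-methyl-3-(2-methylbut-3-en-2-yl)cyclopentan-1-one | O=C1CC[C@@H](C(C)(C)C=C)[C@]1(C)CC=C | intermediate
8 | (3aS,7aS)-4,4,7a-trimethyl-2,3,3a,4,7,7a-hexahydro-1H-inden-1-one | O=C1CC[C@H]2C(C)(C)C=CC[C@]12C | intermediate
9 | 4-methyl-3,6-dihydro-2H-pyran | CC1=CCOCC1 | starting material
10 | acetyl bromide | CC(=O)Br | starting material
11 | (3Z)-5-bromo-3-methylpent-3-en-1-yl acetate | CC(=O)OCC/C(C)=C\CBr | intermediate
12 | dibromomethane | BrCBr | starting material
13 | lithium (1S,3aS,7aS)-1-(dibromomethyl)-4,4,7a-trimethyl-2,3,3a,4,7,7a-hexahydro-1H-inden-1-olate (expected major C1 epimer) | [Li]O[C@@]1(C(Br)Br)CC[C@H]2C(C)(C)C=CC[C@]12C | intermediate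
14 | lithium (4aS,8aS)-5,5,8a-trimethyl-3,4,4a,5,8,8a-hexahydronaphthalen-2-olate | [Li]OC1=C[C@@]2(C)CC=CC(C)(C)[C@@H]2CC1 | intermediate
15 | (3Z)-3-methyl-5-[(1S,4aS,8aS)-5,5,8a-trimethyl-2-oxo-1,2,3,4,4a,5,8,8a-octahydronaphthalen-1-yl]pent-3-en-1-yl acetate | CC(=O)OCC/C(C)=C\C[C@@H]1C(=O)CC[C@H]2C(C)(C)C=CC[C@]12C | intermediate
16 | (3Z)-3-methyl-5-[(1R,4aS,8aS)-5,5,8a-trimethyl-2-oxo-1,2,3,4,4a,5,8,8a-octahydronaphthalen-1-yl]pent-3-en-1-yl acetate | CC(=O)OCC/C(C)=C\C[C@H]1C(=O)CC[C@H]2C(C)(C)C=CC[C@]12C | intermediate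
17 | (3S)-3-methyl-5-[(1R,4aS,8aS)-5,5,8a-trimethyl-2-oxodecahydronaphthalen-1-yl]pentyl acetate | CC(=O)OCC[C@@H](C)CC[C@H]1C(=O)CC[C@H]2C(C)(C)CCC[C@]12C | intermediate
18 | (3S)-3-methyl-5-[(1R,4aS,8aS)-5,5,8a-trimethyl-2-(trifluoromethanesulfonyloxy)-1,4,4a,5,6,7,8,8a-octahydronaphthalen-1-yl]pentyl acetate | CC(=O)OCC[C@@H](C)CC[C@H]1C(OS(=O)(=O)C(F)(F)F)=CC[C@H]2C(C)(C)CCC[C@]12C | intermediate
19 | carbon monoxide | [C-]#[O+] | starting material
20 | (1R,4aS,8aS)-1-[(3S)-5-acetoxy-3-methylpentyl]-5,5,8a-trimethyl-1,4,4a,5,6,7,8,8a-octahydronaphthalene-2-carboxylic acid | CC(=O)OCC[C@@H](C)CC[C@H]1C(C(=O)O)=CC[C@H]2C(C)(C)CCC[C@]12C | target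

## Step count and risks

Total steps: 8. Longest linear sequence: 7 (steps 1, 2, 3, 5, 6, 7, 8; step 4 is the side branch).

**Step 2** (new reaction: enantio- and γ-selectivity on a hindered α-methyl enone, then formation of a congested quaternary centre). The fallback sets out from 3 (with 2 and 4) and comes back at 8. The conjugate Hosomi–Sakurai addition is run with an achiral silyl Lewis acid (Me3SiNTf2 from HNTf2, the known racemic reaction), followed by the same MeLi/allyl bromide trapping and metathesis. This gives 5, 6, 7 and 8 as racemates, that is, together with the enantiomeric silyl enol ether F1, the enantiomeric lithium enolate F2, the enantiomeric cyclopentanone F3 and the enantiomeric hydrindenone F4. NaBH4 reduces the racemic ketone from the face opposite the angular methyl to the (1S,3aS,7aS)-indenol F5 and its enantiomeric indenol F6. Esterification with (S)-O-methylmandelic acid (DCC, DMAP) gives the diastereomeric mandelate ester F7 (from F5) and mandelate ester F8 (from F6), which are separated on silica. LiOH cleaves F7 back to F5, and Dess–Martin oxidation returns enantiopure 8.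

**Step 5** (migration of the quaternary carbon must beat that of the CH2, and a hindered enolate must be alkylated in the presence of an acetate). The fallback sets out from 8 and comes back at 17. Vinylmagnesium bromide/CeCl3 adds to 8 from the α face to give the vinyl carbinol F9. NBS then triggers a bromonium-induced semipinacol shift of the more substituted carbon to the bromomethyl ketone F10, and DBU eliminates HBr to the exocyclic enone F11. Separately, Cu-catalysed methylboration (B2pin2, MeI) of but-3-yn-1-yl acetate F12 gives the (E)-alkenyl boronate F13. Rh-catalysed 1,4-addition of F13 to F11, with axial protonation at C9, gives the (E)-dienyl keto acetate F14 (the E isomer of 16). F14 is hydrogenated as in step 6 with the opposite ligand enantiomer to reach 17.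

**Step 6** (enantioselectivity on a Z-trisubstituted, essentially unfunctionalised alkene). The fallback sets out from 16 and comes back at 17. K2CO3/MeOH removes the acetate to give the homoallylic alcohol F15. Hydroxyl-directed hydrogenation with Ru(OAc)2(BINAP) (enantiomer chosen for 13S) reduces only the side-chain alkene to the (13S)-hydroxy enone F16. H2 over Pd/C saturates ring A to the saturated hydroxy ketone F17, and Ac2O/pyridine gives 17.

## Further compounds

F1 | step 2 | trimethyl{[(3R)-2-methyl-3-(2-methylbut-3-en-2-yl)cyclopent-1-en-1-yl]oxy}silane | C[Si](C)(C)OC1=C(C)[C@@H](C(C)(C)C=C)CC1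
F2 | step 2 | lithium (3R)-2-methyl-3-(2-methylbut-3-en-2-yl)cyclopent-1-en-1-olate | [Li]OC1=C(C)[C@@H](C(C)(C)C=C)CC1
F3 | step 2 | (2R,3R)-2-allyl-2-methyl-3-(2-methylbut-3-en-2-yl)cyclopentan-1-one | O=C1CC[C@H](C(C)(C)C=C)[C@@]1(C)CC=C
F4 | step 2 | (3aR,7aR)-4,4,7a-trimethyl-2,3,3a,4,7,7a-hexahydro-1H-inden-1-one | O=C1CC[C@@H]2C(C)(C)C=CC[C@@]12C
F5 | step 2 | (1S,3aS,7aS)-4,4,7a-trimethyl-2,3,3a,4,7,7a-hexahydro-1H-inden-1-ol | O[C@H]1CC[C@H]2C(C)(C)C=CC[C@]12C
F6 | step 2 | (1R,3aR,7aR)-4,4,7a-trimethyl-2,3,3a,4,7,7a-hexahydro-1H-inden-1-ol | O[C@@H]1CC[C@@H]2C(C)(C)C=CC[C@@]12C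
F7 | step 2 | (1S,3aS,7aS)-4,4,7a-trimethyl-2,3,3a,4,7,7a-hexahydro-1H-inden-1-yl (S)-2-methoxy-2-phenylacetate | CO[C@H](C(=O)O[C@H]1CC[C@H]2C(C)(C)C=CC[C@]12C)c1ccccc1
F8 | step 2 | (1R,3aR,7aR)-4,4,7a-trimethyl-2,3,3a,4,7,7a-hexahydro-1H-inden-1-yl (S)-2-methoxy-2-phenylacetate | CO[C@H](C(=O)O[C@@H]1CC[C@@H]2C(C)(C)C=CC[C@@]12C)c1ccccc1
F9 | step 5 | (1R,3aS,7aS)-1-ethenyl-4,4,7a-trimethyl-2,3,3a,4,7,7a-hexahydro-1H-inden-1-ol | O[C@@]1(C=C)CC[C@H]2C(C)(C)C=CC[C@]12C
F10 | step 5 | (1R,4aS,8aS)-1-(bromomethyl)-5,5,8a-trimethyl-3,4,4a,5,8,8a-hexahydronaphthalen-2(1H)-one | BrC[C@H]1C(=O)CC[C@H]2C(C)(C)C=CC[C@]12C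
F11 | step 5 | (4aS,8aS)-5,5,8a-trimethyl-1-methylidene-3,4,4a,5,8,8a-hexahydronaphthalen-2(1H)-one | C=C1C(=O)CC[C@H]2C(C)(C)C=CC[C@]12C
F12 | step 5 | but-3-yn-1-yl acetate | CC(=O)OCCC#C
F13 | step 5 | (3E)-3-methyl-4-(4,4,5,5-tetramethyl-1,3,2-dioxaborolan-2-yl)but-3-en-1-yl acetate | CC(=O)OCC/C(C)=C/B1OC(C)(C)C(C)(C)O1
F14 | step 5 | (3E)-3-methyl-5-[(1R,4aS,8aS)-5,5,8a-trimethyl-2-oxo-1,2,3,4,4a,5,8,8a-octahydronaphthalen-1-yl]pent-3-en-1-yl acetate | CC(=O)OCC/C(C)=C/C[C@H]1C(=O)CC[C@H]2C(C)(C)C=CC[C@]12C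
F15 | step 6 | (1R,4aS,8aS)-1-[(2Z)-5-hydroxy-3-methylpent-2-en-1-yl]-5,5,8a-trimethyl-3,4,4a,5,8,8a-hexahydronaphthalen-2(1H)-one | OCC/C(C)=C\C[C@H]1C(=O)CC[C@H]2C(C)(C)C=CC[C@]12C
F16 | step 6 | (1R,4aS,8aS)-1-[(3S)-5-hydroxy-3-methylpentyl]-5,5,8a-trimethyl-3,4,4a,5,8,8a-hexahydronaphthalen-2(1H)-one | OCC[C@@H](C)CC[C@H]1C(=O)CC[C@H]2C(C)(C)C=CC[C@]12C
F17 | step 6 | (1R,4aS,8aS)-1-[(3S)-5-hydroxy-3-methylpentyl]-5,5,8a-trimethyloctahydronaphthalen-2(1H)-one | OCC[C@@H](C)CC[C@H]1C(=O)CC[C@H]2C(C)(C)CCC[C@]12C
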